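**Retrosynthetic overview**

1. Numbering follows the ring carbons in the order of the target SMILES: C1 (=CH2), C2, C3 (quaternary bridgehead), C4, C5 (carbinol), C6 (CH bridgehead), C7 (C–CH3 bridge), C8–C10, C11 (CMe2). Ring A = C3, C7–C11. Ring B = C3–C7.
2. Feature used: C3 and C7, the adjacent quaternary carbons shared by ring A and the norbornane, are the alkene carbons of a 2,6,6-trimethylcyclohexene that bears C4 on C3. The target is this alkene bridged on one face by C6 (to C7) and by C1–C2 (to C3).
3. Disconnections: the C5–O caffeate ester; C1=CH2 back to a C1 ketone; removal of C2 (norbornanone back to a bicyclo[2.1.1]hexan-5-one with a C1–C3 bond); then C1–C3 and C6–C7 together by a crossed intramolecular ketene–alkene [2+2].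
4. Ring order: ring A is bought. The cyclobutanone (C1–C3–C7–C6) and ring B close together in the cycloaddition. The four-membered ring is then enlarged to the C1–C2–C3–C7–C6 ring.
5. Stereochemistry: C5 is set by asymmetric hydrogenation and relays its configuration to C3, C6 and C7 in the cycloaddition. C5 is inverted at the end by oxidation and endo-face reduction.

Key step: step 6

Remark on the structure: read from the SMILES, the C5 oxygen is exo (on the side of the C7 bridge). The C7 methyl lies over the C4–C5 bridge and C8 lies over the C1–C2 bridge. In the numbering used here the target is (3R,5R,6R,7S). CIP letters at C3 change along the route with the priorities only, not with the geometry.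

Assumption: the C1 carbinol centre created in step 8 is drawn for attack from the C4–C5 side. It has no consequence, because C1 returns to sp2 in step 9.

**Step 1**
Reactants: 1 β-homocyclocitral; 2 ethyl diazoacetate
Product: 3 ethyl 3-oxo-4-(2,6,6-trimethylcyclohex-1-en-1-yl)butanoate
Conditions: SnCl2 (10 mol %), CH2Cl2, rt
Reagents that add atoms: none
Why: Roskamp homologation: SnCl2 activates the aldehyde towards the diazo carbon, and a 1,2-hydride shift with loss of N2 gives the β-keto ester under conditions too mild to move the tetrasubstituted alkene.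

**Step 2**
Reactants: 3 β-keto ester
Product: 4 ethyl (S)-3-hydroxy-4-(2,6,6-trimethylcyclohex-1-en-1-yl)butanoate
Conditions: RuCl2[(S)-BINAP] (0.5 mol %), H2 (50 atm), EtOH, 40 °C
Reagents that add atoms: none
Why: Noyori asymmetric hydrogenation of a β-keto ester: the ketone is reduced inside the ester-chelated ruthenium complex, (S)-BINAP gives the (S)-carbinol in the same sense as for simple 3-oxoalkanoates (the priority order O > CH2CO2Et > CH2-ring > H is unchanged), and this catalyst does not hydrogenate the unactivated tetrasubstituted alkene.

**Step 3**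
Reactants: 4 (S)-β-hydroxy ester
Product: 5 ethyl (S)-3-(tert-butyldimethylsilyloxy)-4-(2,6,6-trimethylcyclohex-1-en-1-yl)butanoate
Conditions: TBSCl, imidazole, DMF, rt
Reagents that add atoms: tert-butyldimethylsilyl chloride, CC(C)(C)[Si](C)(C)Cl
Why: Imidazole-promoted silylation of a secondary alcohol leaves C5 untouched and installs the large group that later steers the cycloaddition.

**Step 4**
Reactants: 5 silyloxy ester
Product: 6 (S)-3-(tert-butyldimethylsilyloxy)-4-(2,6,6-trimethylcyclohex-1-en-1-yl)butanoic acid
Conditions: LiOH, THF–MeOH–H2O, rt; then cold 1 M HCl to pH 4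
Reagents that add atoms: lithium hydroxide, [Li+].[OH-]
Why: Ester saponification at room temperature, in which the carboxylate once formed resists β-elimination and the secondary silyl ether withstands hydroxide and a brief cold acidification.

**Step 5**
Reactants: 6 silyloxy acid
Product: 7 (S)-3-(tert-butyldimethylsilyloxy)-4-(2,6,6-trimethylcyclohex-1-en-1-yl)butanoyl chloride
Conditions: 1-chloro-N,N,2-trimethylpropenylamine (1.1 equiv), CH2Cl2, 0 °C to rt; evaporated and used crude
Reagents that add atoms: 1-chloro-N,N,2-trimethylprop-1-en-1-amine, CC(C)=C(Cl)N(C)C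
Why: Acid chloride formation with an α-chloroenamine runs under neutral conditions without free HCl, so neither the silyl ether nor the acid-sensitive alkene is touched.

**Step 6**
Reactants: 7 acid chloride
Product: 9 ring A-fused bicyclo[2.1.1]hexan-5-one (3S,5S,6R,7S) in which the C1 ketone bridges C3 and C6 and the C5 silyloxy group is syn to the C1 bridge, via ketene 8 (not isolated)
Conditions: Et3N (3 equiv), toluene, reflux, 7 added by syringe pump (final ca. 0.005 M)
Reagents that add atoms: none
Why: Et3N removes HCl from 7 to give aldoketene 8, kept dilute by slow addition so that it meets its own alkene rather than a second ketene, and the electron-rich C3=C7 bond then attacks the electrophilic sp carbon C1 while the developing enolate carbon C6 closes on C7 in a concerted but asynchronous thermal [2+2] (C1–C3 bonding ahead of C6–C7, positive charge building on tertiary C7). The closest known reaction type is the intramolecular ketene–alkene cycloaddition of ketenes from hex-5-enoyl chlorides, whose two-atom tether leads to bicyclo[2.1.1]hexan-5-ones, and here it is applied to a tetrasubstituted cyclohexene. The cyclobutanone (C1–C3–C7–C6) closes through the two new bonds on one face of the alkene, ring B (C3–C4–C5–C6–C7) closes through the C6–C7 bond as the C4–C5 tether spans the diagonal C3/C6 positions of the four-membered ring, and the parallel orientation would need a bicyclo[2.2.0]hexanone, so the tether length secures the crossed regiochemistry. C3 and C7 are set by suprafacial addition to the ring alkene, so that C4 and the C7 methyl, cis on the alkene, stay on the same side (methyl over the C4–C5 bridge, C8 towards C1), and C6 is fixed by the bridge. The face of the alkene is chosen by the C5 stereocentre, because in the favoured transition state the silyloxy group points to the flat ketene side and the C5 hydrogen points to the C7 methyl, which from (S)-C5 should give (3S,6R,7S) with the silyloxy group syn to the C1 bridge. The minor facial isomer has to be removed by chromatography at this stage, since it would become the enantiomeric skeleton once C5 is oxidised.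

**Step 7**
Reactants: 10 diphenyl diselenide
Product: 12 bis(phenylseleno)methane, via sodium benzeneselenolate 11 (not isolated)
Conditions: NaBH4, EtOH, 0 °C to rt; then CH2Br2, rt to 50 °C
Reagents that add atoms: dibromomethane, BrCBr; sodium borohydride, [Na+].[BH4-] (sodium of 11 only)
Why: Borohydride cleaves the Se–Se bond to the selenolate, which displaces both bromides of CH2Br2 by SN2 to give the selenoacetal.

**Step 8**
Reactants: 9 cyclobutanone; 12 bis(phenylseleno)methane
Product: 14 C1 tertiary carbinol (1R,3S,5S,6R,7S) bearing CH2SePh on the C4–C5 side, via (phenylseleno)methyllithium 13 (not isolated)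
Conditions: 12, n-BuLi, THF, −78 °C; then 9, −78 to −40 °C; then H2O
Reagents that add atoms: n-butyllithium, [Li]CCCC (lithium of 13 only)
Why: Selenium–lithium exchange on the selenoacetal followed by 1,2-addition: α-selenoalkyllithiums are slim, strongly nucleophilic reagents that add even to very hindered ketones, the strained and non-enolisable C1 carbonyl (both α-carbons are bridgeheads) is approached from the C4–C5 side because C8 closes the C7 side, and the new C1 centre is erased in step 9.

**Step 9**
Reactants: 14 β-hydroxy selenide
Product: 17 norbornanone (3S,5S,6R,7S) with the C1 ketone and the new C2 methylene between C1 and C3 and the C5 silyloxy group endo, via selenoxide 15 (not isolated), via selenone 16 (not isolated)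
Conditions: mCPBA (3 equiv), CH2Cl2, 0 °C to rt
Reagents that add atoms: mCPBA, O=C(OO)c1cccc(Cl)c1 (its oxygen sits on selenium in 15 and 16 and leaves with it)
Why: Peracid takes selenium through to the selenone because syn-elimination is impossible (C1 has no hydrogen), and the selenonyl group then leaves the primary carbon in a semipinacol (Tiffeneau–Demjanov-type) 1,2-shift driven by release of bicyclo[2.1.1]hexane strain, in which fully substituted C3, anti to the bulky leaving group in the least crowded rotamer, migrates with retention rather than C6, which is less substituted and deactivated by the neighbouring C5–O bond.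

**Step 10**
Reactants: 17 norbornanone
Product: 18 C1-methylene compound (3R,5S,6R,7S) with the C5 silyloxy group endo
Conditions: Ph3PCH3Br, KOt-Bu, toluene, 90 °C
Reagents that add atoms: methyltriphenylphosphonium bromide, C[P+](c1ccccc1)(c1ccccc1)c1ccccc1.[Br-]
Why: Wittig methylenation with ylide generated by KOt-Bu at raised temperature, a protocol that serves for camphor-type hindered ketones, while C6 can neither epimerise nor expel the C5 silyloxy group because its enolate would violate Bredt's rule.

**Step 11**
Reactants: 18 silyl ether
Product: 19 C5-endo alcohol (3R,5S,6R,7S)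
Conditions: Bu4NF, THF, rt to 50 °C
Reagents that add atoms: none
Why: Fluoride cleavage of the silyl ether is driven by the Si–F bond, and nothing else in the molecule is sensitive to Bu4NF.

**Step 12**
Reactants: 19 endo alcohol
Product: 20 C5 ketone (3R,6R,7S) with C1=CH2
Conditions: Dess–Martin periodinane, CH2Cl2, 0 °C to rt
Reagents that add atoms: none
Why: Dess–Martin oxidation under nearly neutral conditions, after which the β,γ-unsaturated ketone cannot slip into conjugation because the intervening C6 is a bridgehead.

**Step 13**
Reactants: 20 C5 ketone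
Product: 21 C5-exo alcohol (3R,5R,6R,7S)
Conditions: LiBH(s-Bu)3, THF, −78 to 0 °C; then NaOH, H2O2
Reagents that add atoms: none
Why: Diastereoselective ketone reduction with a bulky borohydride: the exo face of C5 lies under the C7 methyl as in camphor while the endo face is open (C1 is sp2 and carries no endo hydrogen), so hydride should arrive endo and place the hydroxyl exo, (5R), as in the target.

**Step 14**
Reactants: 22 caffeic acid
Product: 24 (E)-3-[3,4-bis(tert-butyldimethylsilyloxy)phenyl]acrylic acid, via tris-silyl caffeate 23 (not isolated)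
Conditions: TBSCl (3.5 equiv), imidazole, DMF, rt; then AcOH–THF–H2O, rt
Reagents that add atoms: tert-butyldimethylsilyl chloride, CC(C)(C)[Si](C)(C)Cl
Why: Exhaustive silylation followed by selective hydrolysis of the far more labile silyl ester in aqueous acetic acid, which leaves both aryl silyl ethers in place.

**Step 15**
Reactants: 21 exo alcohol; 24 bis-silyl caffeic acid
Product: 25 C5-exo (E)-3,4-bis(tert-butyldimethylsilyloxy)cinnamate (3R,5R,6R,7S)
Conditions: DCC, DMAP (cat.), CH2Cl2, 0 °C to rt
Reagents that add atoms: none
Why: Steglich esterification, in which DMAP relays the carbodiimide-activated acid to the hindered exo alcohol with retention at C5 and without touching the E alkene.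

**Step 16**
Reactants: 25 protected ester
Product: 26 target, C5-exo caffeate (3R,5R,6R,7S)
Conditions: Bu4NF, AcOH, THF, 0 °C
Reagents that add atoms: none
Why: Fluoride cleaves aryl silyl ethers rapidly, and acetic acid buffers the catecholate so that neither ester cleavage nor air oxidation of the catechol sets in.

**Compound list**

1 | β-homocyclocitral, (2,6,6-trimethylcyclohex-1-en-1-yl)acetaldehyde | O=CCC1=C(C)CCCC1(C)C | starting material
2 | ethyl diazoacetate | CCOC(=O)C=[N+]=[N-] | starting material
3 | ethyl 3-oxo-4-(2,6,6-trimethylcyclohex-1-en-1-yl)butanoate | CCOC(=O)CC(=O)CC1=C(C)CCCC1(C)C | intermediate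
4 | ethyl (S)-3-hydroxy-4-(2,6,6-trimethylcyclohex-1-en-1-yl)butanoate | CCOC(=O)C[C@@H](O)CC1=C(C)CCCC1(C)C | intermediate
5 | ethyl (S)-3-(tert-butyldimethylsilyloxy)-4-(2,6,6-trimethylcyclohex-1-en-1-yl)butanoate | CCOC(=O)C[C@@H](O[Si](C)(C)C(C)(C)C)CC1=C(C)CCCC1(C)C | intermediate
6 | (S)-3-(tert-butyldimethylsilyloxy)-4-(2,6,6-trimethylcyclohex-1-en-1-yl)butanoic acid | OC(=O)C[C@@H](O[Si](C)(C)C(C)(C)C)CC1=C(C)CCCC1(C)C | intermediate
7 | (S)-3-(tert-butyldimethylsilyloxy)-4-(2,6,6-trimethylcyclohex-1-en-1-yl)butanoyl chloride | ClC(=O)C[C@@H](O[Si](C)(C)C(C)(C)C)CC1=C(C)CCCC1(C)C | intermediate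
8 | (S)-3-(tert-butyldimethylsilyloxy)-4-(2,6,6-trimethylcyclohex-1-en-1-yl)but-1-en-1-one (ketene, not isolated) | O=C=C[C@@H](O[Si](C)(C)C(C)(C)C)CC1=C(C)CCCC1(C)C | intermediate
9 | (3S,5S,6R,7S) ring A-fused bicyclo[2.1.1]hexan-5-one; C1 ketone bridges C3 and C6, C7 methyl over the C4–C5 bridge, C5 OTBS syn to the C1 bridge | O=C1[C@]23C[C@H](O[Si](C)(C)C(C)(C)C)[C@H]1[C@]2(C)CCCC3(C)C | intermediate
10 | diphenyl diselenide | c1ccc(cc1)[Se][Se]c1ccccc1 | starting material
11 | sodium benzeneselenolate (not isolated) | [Na+].[Se-]c1ccccc1 | intermediate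
12 | bis(phenylseleno)methane | C([Se]c1ccccc1)[Se]c1ccccc1 | intermediate
13 | (phenylseleno)methyllithium (not isolated) | [Li]C[Se]c1ccccc1 | intermediate
14 | (1R,3S,5S,6R,7S) C1 carbinol of 9 with CH2SePh on the C4–C5 side and OH towards C7 | O[C@@]1(C[Se]c4ccccc4)[C@]23C[C@H](O[Si](C)(C)C(C)(C)C)[C@H]1[C@]2(C)CCCC3(C)C | intermediate
15 | selenoxide of 14 (mixture at selenium, not isolated) | O[C@@]1(C[Se](=O)c4ccccc4)[C@]23C[C@H](O[Si](C)(C)C(C)(C)C)[C@H]1[C@]2(C)CCCC3(C)C | intermediate
16 | selenone of 14 (not isolated) | O[C@@]1(C[Se](=O)(=O)c4ccccc4)[C@]23C[C@H](O[Si](C)(C)C(C)(C)C)[C@H]1[C@]2(C)CCCC3(C)C | intermediate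
17 | (3S,5S,6R,7S) ring A-fused norbornanone; C1 ketone, C2 methylene between C1 and C3, C5 OTBS endo | O=C1C[C@]23C[C@H](O[Si](C)(C)C(C)(C)C)[C@H]1[C@]2(C)CCCC3(C)C | intermediate
18 | (3R,5S,6R,7S) C1-methylene compound, C5 OTBS endo | C=C1C[C@]23C[C@H](O[Si](C)(C)C(C)(C)C)[C@H]1[C@]2(C)CCCC3(C)C | intermediate
19 | (3R,5S,6R,7S) C5-endo alcohol | C=C1C[C@]23C[C@H](O)[C@H]1[C@]2(C)CCCC3(C)C | intermediate
20 | (3R,6R,7S) C5 ketone with C1=CH2 | C=C1C[C@]23CC(=O)[C@H]1[C@]2(C)CCCC3(C)C | intermediate
21 | (3R,5R,6R,7S) C5-exo alcohol | C=C1C[C@]23C[C@@H](O)[C@H]1[C@]2(C)CCCC3(C)C | intermediate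
22 | caffeic acid | O=C(O)/C=C/c1ccc(O)c(O)c1 | starting material
23 | tert-butyldimethylsilyl (E)-3-[3,4-bis(tert-butyldimethylsilyloxy)phenyl]acrylate (not isolated) | CC(C)(C)[Si](C)(C)OC(=O)/C=C/c1ccc(O[Si](C)(C)C(C)(C)C)c(O[Si](C)(C)C(C)(C)C)c1 | intermediate
24 | (E)-3-[3,4-bis(tert-butyldimethylsilyloxy)phenyl]acrylic acid | OC(=O)/C=C/c1ccc(O[Si](C)(C)C(C)(C)C)c(O[Si](C)(C)C(C)(C)C)c1 | intermediate
25 | (3R,5R,6R,7S) C5-exo (E)-3,4-bis(tert-butyldimethylsilyloxy)cinnamate | C=C1C[C@]23C[C@@H](OC(=O)/C=C/c4ccc(O[Si](C)(C)C(C)(C)C)c(O[Si](C)(C)C(C)(C)C)c4)[C@H]1[C@]2(C)CCCC3(C)C | intermediate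
26 | CNP0308742.2, (3R,5R,6R,7S) C5-exo caffeate | C=C1C[C@]23C[C@@H](OC(=O)/C=C/c4ccc(O)c(O)c4)[C@H]1[C@]2(C)CCCC3(C)C | target

**Total step count:** 16.
**Longest linear sequence:** 14 steps (steps 1–6, 8–13, 15, 16).

**Steps most likely to fail**

**Step 6.**
- Both new bonds end at fully substituted carbons next to C11, so the cycloaddition may be slower than ketene dimerisation.
- A stepwise course may be diverted by proton transfer from the C7 methyl or C8 to C6 (an ene-type outcome).
- Loss of silanolate from the β-position and weak discrimination between the two alkene faces are further ways to lose material.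
- Fallback: it sets out from 7. Pyrrolidine and Et3N in CH2Cl2 give the pyrrolidine amide F1. Tf2O and 2,4,6-collidine in refluxing 1,2-dichloroethane convert it into the keteniminium triflate F2. This is a much stronger electrophile than the ketene and cannot dimerise. It closes the same two bonds to the cyclobutaniminium triflate F3. Hydrolysis with aqueous NaHCO3 comes back to the route at 9.

**Step 9.**
- The hydroxyl group may close on the CH2 carbon (epoxide formation) instead of the 1,2-shift.
- The oxidation may stall before the selenone stage.
- Excess peracid may go on to a Baeyer–Villiger oxidation of the strained ketone.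
- Some migration of C6 in place of C3 is also conceivable.
- Fallback: it sets out from 9 and needs neither selenium nor peracid. Corey–Chaykovsky methylenation with dimethylsulfonium methylide (trimethylsulfonium iodide, NaH, DMSO–THF) gives the spiro-epoxide F4. Lithium iodide in refluxing THF opens it at the CH2 carbon to the lithium iodo-alkoxide F5. This undergoes the same strain-driven shift of C3 with loss of iodide and comes back to the route at 17.

**Step 10.**
- Addition to the C1 carbonyl may be very slow, because the exo face lies under C8 and the endo face is crowded by the C5 silyloxy group. Reversible enolisation at C2 could then consume the ylide.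
- Fallback: it sets out from 17 and changes the order of events. HF·pyridine in THF removes the silyl group first to give the hydroxy ketone F6, whose endo face is much less crowded. Non-basic Takai–Lombardo methylenation (Zn, CH2Br2, TiCl4, THF–CH2Cl2) tolerates a free hydroxyl and avoids alkoxide-triggered retro-aldol cleavage. It comes back to the route at 19.

**Further compounds**

F1 | step 6 | (S)-3-(tert-butyldimethylsilyloxy)-1-(pyrrolidin-1-yl)-4-(2,6,6-trimethylcyclohex-1-en-1-yl)butan-1-one | O=C(C[C@@H](O[Si](C)(C)C(C)(C)C)CC1=C(C)CCCC1(C)C)N1CCCC1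
F2 | step 6 | keteniminium triflate derived from F1 | C1CC[N+](=C=C[C@@H](O[Si](C)(C)C(C)(C)C)CC2=C(C)CCCC2(C)C)C1.[O-]S(=O)(=O)C(F)(F)F
F3 | step 6 | cyclobutaniminium triflate (pyrrolidinium ylidene at C1 of the skeleton of 9) | C1CC[N+](=C4[C@]23C[C@H](O[Si](C)(C)C(C)(C)C)[C@H]4[C@]2(C)CCCC3(C)C)C1.[O-]S(=O)(=O)C(F)(F)F
F4 | step 9 | spiro-epoxide at C1 of the skeleton of 9 (CH2 on the C4–C5 side) | C1O[C@]14[C@]23C[C@H](O[Si](C)(C)C(C)(C)C)[C@H]4[C@]2(C)CCCC3(C)C
F5 | step 9 | lithium alkoxide of the C1 iodomethyl carbinol | [Li+].[O-][C@@]1(CI)[C@]23C[C@H](O[Si](C)(C)C(C)(C)C)[C@H]1[C@]2(C)CCCC3(C)C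
F6 | step 10 | C5-endo hydroxy C1 ketone | O=C1C[C@]23C[C@H](O)[C@H]1[C@]2(C)CCCC3(C)C
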